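**Assumptions (one line):** The target is (2S)-2',5'-diprenyl-eriodictyol. Natural (2S)-eriodictyol is commercially available from citrus or yerba santa sources. Its 7-OH is the most acidic phenol, so it can be masked selectively in the presence of the catechol.

## Retrosynthetic overview
1. Sigmoidin A ⇐ acid removal of a 7-O-MOM group from the 2',5'-diprenylated flavanone.
2. The 2',5'-diprenyl catechol pattern ⇐ a double aromatic Claisen [3,3] rearrangement of a catechol bis(1,1-dimethylallyl) ether. The 3'-O group can only migrate to C2' (C4' is occupied), and the 4'-O group can only migrate to C5'.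
3. The bis(1,1-dimethylallyl) ether ⇐ Lindlar reduction of the bis(1,1-dimethylpropargyl) ether ⇐ Cu-catalysed etherification of the catechol with 3-chloro-3-methylbut-1-yne.
4. All rings and the C2 (S) stereocentre come from (S)-eriodictyol, so no ring is formed in the route and C2 is never touched. The 7-OH is masked as a MOM ether.

## Forward route

**Step 1**
Reactants: **1** (2S)-eriodictyol; **2** chloromethyl methyl ether (MOMCl)
Product: **3** (2S)-7-O-MOM-eriodictyol
Conditions: MOMCl (1.05 equiv), K2CO3 (1.1 equiv), acetone, 0 °C → rt
Reagents that add atoms: MOMCl, COCCl
Why: The 7-OH is the most acidic phenol (para to the C4 carbonyl), so one equivalent of weak base and one equivalent of electrophile alkylates it selectively. The 5-OH is H-bonded to the carbonyl and the catechol is less acidic. C2 is not involved and keeps its (S) configuration.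

**Step 2**
Reactants: **3**; **4** 3-chloro-3-methylbut-1-yne
Product: **5** (2S)-7-O-MOM-3',4'-bis-O-(1,1-dimethylpropargyl)eriodictyol
Conditions: **4** (4 equiv), K2CO3, KI (cat.), CuI (cat.), DMF, rt → 40 °C, monitored to stop at full conversion
Reagents that add atoms: 3-chloro-3-methylbut-1-yne, CC(C)(Cl)C#C
Why: Cu-mediated propargylic etherification (via a Cu-allenylidene or propargyl cation) installs tertiary propargyl ethers on phenols. The two catechol OH groups react, while the chelated 5-OH is inert. No stereocentre is formed or altered, and the mild, short conditions avoid ring-opening racemisation of the flavanone.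

**Step 3**
Reactant: **5**
Product: **6** (2S)-7-O-MOM-3',4'-bis-O-(1,1-dimethylallyl)eriodictyol
Conditions: H2 (1 atm), Lindlar catalyst (Pd/CaCO3/Pb), quinoline, EtOAc, rt
Reagents that add atoms: none (H2 only adds hydrogen)
Why: Lindlar semihydrogenation converts the terminal alkynes to vinyl groups (syn addition of H2) and leaves the aryl ketone, the aryl ethers and the MOM ether untouched. The quinoline poison prevents over-reduction. The stereocentre is untouched.

**Step 4**
Reactant: **6**
Product: **7** (2S)-7-O-MOM-sigmoidin A (2',5'-diprenyl-7-O-MOM-eriodictyol)
Conditions: PhCl, 130 °C, sealed tube, Ar, BHT (radical inhibitor), 12 h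
Reagents that add atoms: none
Why: This is the aromatic Claisen rearrangement ([3,3]-sigmatropic, chair transition state). Each O–C(CH3)2–CH=CH2 group transposes so that the terminal CH2 bonds to the ortho carbon, and tautomerisation of the dienone restores the aromatic ring, giving the normal prenyl group. Regiochemistry is fixed by the ring substitution: the 3'-O ether can only reach C2', and the 4'-O ether can only reach C5'. No new stereocentre is formed; neutral, non-polar conditions leave C2 intact.

**Step 5**
Reactant: **7**
Product: **8** sigmoidin A, (2S)-5,7,3',4'-tetrahydroxy-2',5'-diprenylflavanone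
Conditions: cat. conc. HCl, MeOH, rt (monitor closely)
Reagents that add atoms: none (the MOM group leaves as CH2(OMe)2 or MeOH and CH2O)
Why: Aryl MOM acetals hydrolyse in mild acid, while the flavanone, the free catechol, the 5-OH and the prenyl alkenes survive short treatment at rt. C2 is not scrambled because the conditions are acidic and non-basic.

## Checks performed
- **Structure:** Product 8 has a flavanone core (A ring 5,7-diOH; C ring closed; C2 attached to C1'). The B ring carries C1' (flavanone), C2' prenyl, C3' OH, C4' OH, C5' prenyl and C6' H. This matches the target SMILES.
- **Configuration:** In the target, the C2 neighbour order is aryl, H, O, C3 with @@, which gives (S). Compounds 1 and 3 to 8 are written with the same neighbour order and the same @@ tag, so all are (S).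
- **Atom balance:** Step 2 replaces two phenolic H atoms with two C5H7 groups. Step 3 adds 2 H2 per alkyne (4 H2 in total, one per π bond, giving C5H9 groups). Step 4 is an isomerisation. Step 5 removes CH2OCH3 and restores H.
- **Functional-group survival:** The MOM group is stable to base, Cu and Lindlar conditions, and to heating. Aryl ketone, prenyl alkenes and the C-ring ether are stable throughout.
- **Stereocentre:** C2 is never touched after purchase, and there is no base or strong heat in the presence of a free phenoxide beyond the brief steps 1 and 2.

## Compound list
1 | (2S)-eriodictyol | Oc1ccc([C@@H]2CC(=O)c3c(O)cc(O)cc3O2)cc1O | starting material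
2 | chloromethyl methyl ether | COCCl | starting material
3 | (2S)-7-O-MOM-eriodictyol | Oc1ccc([C@@H]2CC(=O)c3c(O)cc(OCOC)cc3O2)cc1O | intermediate
4 | 3-chloro-3-methylbut-1-yne | CC(C)(Cl)C#C | starting material
5 | bis(1,1-dimethylpropargyl) ether of 3 | C#CC(C)(C)Oc1ccc([C@@H]2CC(=O)c3c(O)cc(OCOC)cc3O2)cc1OC(C)(C)C#C | intermediate
6 | bis(1,1-dimethylallyl) ether of 3 | C=CC(C)(C)Oc1ccc([C@@H]2CC(=O)c3c(O)cc(OCOC)cc3O2)cc1OC(C)(C)C=C | intermediate
7 | 7-O-MOM-sigmoidin A | CC(C)=CCc1cc([C@@H]2CC(=O)c3c(O)cc(OCOC)cc3O2)c(CC=C(C)C)c(O)c1O | intermediate
8 | sigmoidin A | CC(C)=CCc1cc([C@@H]2CC(=O)c3c(O)cc(O)cc3O2)c(CC=C(C)C)c(O)c1O | target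

**Total steps:** 5. **Longest linear sequence:** 5 (every step is on the main line from 1).

## Three steps most likely to fail
1. **Step 2 (double tertiary propargylation of the adjacent catechol OH groups; possible racemisation under K2CO3/DMF).** Fallback: build the 1,1-dimethylallyl ethers directly and stepwise. Prepare 2-methylbut-3-en-2-yl trichloroacetimidate from 2-methylbut-3-en-2-ol and Cl3CCN, couple it to one OH with a Lewis acid, and run the first Claisen before the second etherification. This also avoids the Lindlar step.
2. **Step 4 (hindered Claisen into C2', competing ionisation and 1,3-shifts of the tertiary allyl ethers, thermal erosion of C2).** Fallback: use plain O-allyl ethers (allyl bromide, K2CO3), which rearrange cleanly in a double Claisen under microwave heating, then convert the two allyl groups to prenyl groups by cross-metathesis with 2-methylbut-2-ene and a Ru carbene catalyst.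
3. **Step 1 (7-OH versus catechol selectivity).** Fallback: temporarily mask the catechol as its cyclic phenylboronate (or diphenyl ketal), MOM-protect the 7-OH, then release the catechol before step 2.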